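The numbers of this flask come from no measurement; the rest is arithmetic.

Read the flask backwards from its late peaks: ask what level of target can stand there when the catalyst makes it and the remaining starting material eats it.

| setting | noon | dawn |
|---|---|---|
| starting material | 0.0010 M | 0.0010 M |
| reagent | 2.00 equiv | 2.00 equiv |
| free catalyst | 0.15 mol% | 0.15 mol% |
| impurity | 0.25 µM | 0.25 µM |
| temperature | −12 °C | −20 °C |
| time | 1.5 min | 1.5 min |

    starting material + free catalyst ⇌ catalyst intermediate A (K1 = 750 M⁻¹, k1 = 83000 M⁻¹ s⁻¹, Ea1 = 22.0 kJ mol⁻¹, ΔH1 = −43.0 kJ mol⁻¹)
    reagent + catalyst intermediate A ⇌ catalyst intermediate B (K2 = 8100 M⁻¹, k2 = 64000 M⁻¹ s⁻¹, Ea2 = 17.0 kJ mol⁻¹, ΔH2 = −1.00 kJ mol⁻¹)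
    catalyst intermediate B → released group + catalyst intermediate C (k3 = 71 s⁻¹, Ea3 = 59.0 kJ mol⁻¹)
    catalyst intermediate C → free catalyst + target (k4 = 1000 s⁻¹, Ea4 = 38.0 kJ mol⁻¹)
    starting material + target → side product (k5 = 130 M⁻¹ s⁻¹, Ea5 = 36.0 kJ mol⁻¹)
    reagent ⇌ dormant form (K6 = 2.2, k6 = 0.24 s⁻¹, Ea6 = 73.0 kJ mol⁻¹, ΔH6 = −34.0 kJ mol⁻¹)
    free catalyst + impurity → spent catalyst (k7 = 1.9 × 10⁶ M⁻¹ s⁻¹, Ea7 = 23.0 kJ mol⁻¹)
    (constants at −20 °C)

- which of these there is most of at the end, counted by the starting material in it, noon (side product / catalyst intermediate A / starting material / target)
- which of these there is most of at the end, counted by the starting material in it, dawn (side product / catalyst intermediate A / starting material / target)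
- final amount of the leader among these, as a percentage of the starting material charged, in noon
- final amount of the leader among these, as a percentage of the starting material charged, in dawn

- percent here means starting material units held: one side product counts as two
- at −20 °C the constants are as listed, elsewhere as the activation energies and enthalpies make them

**First seconds.** Count the working catalyst as the charge less the impurity, 1.25 µM, and treat it as free, the resting state. This overstates it while much starting material remains. Impurity meets free catalyst within about 0.421 s on the dawn constant, far shorter than the run. At dawn, reagent relaxes towards dormant form with a half-life of 1.99 s, again short. Each turnover uses one reagent, and each side product takes one starting material and one target, so a flask ending in side product spends about 0.500 mM of reagent. Freeze free reagent at that late value: 0.641 mM at noon and 0.469 mM at dawn.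

**The middle.** Catalyst intermediate A either falls back or takes reagent. At dawn, step 3 runs faster than the falling back of catalyst intermediate B, and step 4 faster than step 3, so count every B as passing on. The share of A going forward is 15.6 % at noon and 21.3 % at dawn. Target is made at k1 × share × c(working catalyst) × c(starting material) and lost at k5 × c(target) × c(starting material). Set the two equal and c(starting material) cancels. This gives the plateau level, the target at which making equals loss, k1 × share × c(working catalyst) / k5: 10.1 % of the charge at noon, and 17.0 % at dawn, higher. The time scale of that approach is roughly 7.69 s on the dawn constant at the charged starting material, well inside the run.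

**The end.** On the plateau, each turnover costs two starting material, one by step 1 and one by step 5. Starting material therefore decays exponentially at twice the turnover rate, a pseudo-first-order tail with half-life 0.260 min at noon and 0.261 min at dawn. Subtracting plateau and tail from the charge, this hand reckoning commits at noon to side product at 88.0 %, and at dawn to side product at 81.1 %.

**The forecast.** It names side product at 85 % for noon and side product at 81 % for dawn, saying the side reaction “competes strongly, holding target near 0.1 mM in both runs”. The hand reckoning parts from that level at dawn, where its plateau stands at 0.170 mM.

**The flask.** Noon gives side product at 87.7 % and dawn side product at 81.3 %, so the forecast holds on all four marks. At 1.50 min in noon, target is made 1.03 times as fast as it is used up, and it stands at 9.07 % against a reckoned plateau of 10.1 %. In a neighbour of noon, charged with 0.037 mol% of free catalyst, working catalyst falls to 0.120 µM. With the noon share kept, the plateau is 0.970 % and the half-life 2.71 min, leaving 68.1 % of the starting material. That flask gives target 0.827 %, starting material 71.3 % and side product 27.9 %, with starting material holding the most.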